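The numbers in the tables are calculated on assumed constants; noise was put on by code.

Start at the late readings, where the sum of target and starting material is still falling but the split between them holds steady within the scatter.

| flask | starting material | remark | time |
|---|---|---|---|
| north-west | 0.22 M | run made earlier |  |
| north | 0.88 M | run made earlier |  |
| maple | 0.44 M |  | 80 h |
| oak | 0.44 M |  | 20 h |

- north-west (time / h: target / %, starting material / %): 3.00: 21.6, 76.2; 6.00: 25.3, 70.5; 8.00: 25.1, 69.6; 12.0: 24.6, 67.7; 15.0: 23.4, 66.6; 20.0: 23.6, 65.2
- north (time / h: target / %, starting material / %): 3.00: 21.2, 73.6; 6.00: 23.5, 67.5; 8.00: 23.4, 64.8; 12.0: 23.1, 62.3; 15.0: 22.5, 60.5; 20.0: 20.8, 57.1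

(each reading ± 0.3 percentage points)

1. which one finishes higher in amount of target, in percent of the starting material charged ("neither" within 2 percentage points) (maple / oak / neither)
2. amount of target at the end, in percent of the starting material charged, maple
3. amount of target at the end, in percent of the starting material charged, oak



Keep a ledger of the charge at 20.0 h. In the north-west run, 65.2% is still starting material and 23.6% is target, so the split reads 0.362: call target over starting material at the same moment the target ratio. The north run reads 0.364 at 0.88 M, so freeze the ratio, as one does for a pre-equilibrium.

That leaves one entry to find, the missing part: 11.2% in the north-west run and 22.1% in the north run, about twice as much. Draw a straight line through these against the charge. This splits the loss into a leak of 7.57% that ignores the charge and a pair entry, a second-order loss, of 7.27% at 0.44 M.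

Close oak's books: take both entries from the charge and share the rest between target and starting material in the proportion the ratio gives, which leaves 22.6% target. For maple, at 80 h, let the inverse of what the pair entry leaves grow in step with time, so that entry reaches 23.9%. Freeze the leak as a guess; each point of error there moves target by about a quarter of a point. Maple's books then close at 18.2% target, so I expect oak to finish higher by 4.4 percentage points.

The forecast names oak, with 14.5% for maple, below my figure, and 22.3% for oak, adding “The long extrapolation is the less certain figure”.

The flask gives 17.7% for maple and 22.5% for oak, so oak finishes higher.

    starting material ⇌ target (K = 0.360, k = 0.160 h⁻¹)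
    target ⇌ isomer of the product A (K = 0.0640, k = 0.0130 h⁻¹)
    isomer of the product A ⇌ isomer of the product B (K = 7.10, k = 0.760 h⁻¹)
    isomer of the product B ⇌ starting material (k = 0.0220 h⁻¹)
    2 starting material → self-condensation product (k = 0.00990 M⁻¹ h⁻¹)

Maple's self-condensation product, counted by the starting material it holds, stands at 24.0% of the charge at 80.0 h, beside the 23.9% of the pair entry. Multiply maple's 48.8% of starting material by the target ratio and you get 17.7% target. Now take a neighbour of maple, charged with 1.8 M and read at the same time: its 28.0% of starting material gives 10.1% by the ratio, and it holds 10.3% target.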